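The 3(2H)-furanone ring (O, C3, C2, C1, C10 in germacrane numbering) is read as a methyl ketone enolate that has been C-acylated at C2 and O-alkylated at C10 by a glycidic acid. C10 is a quaternary ether carbon whose neighbour C9 carries oxygen, the signature of an opened 2,3-epoxy acyl unit. In one operation the lithium enolate of a Z-enone is acylated by an epoxy acyl imidazole (C2–C1) and the diketonate oxygen opens the epoxide 5-exo at C10 with inversion (O–C10). This joins the two halves, builds the furanone, sets C10 and frees the C9 hydroxyl. A CrCl2-mediated Barbier lactonization at C6–C7 later closes the ten-membered ring.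

Key step: step 11

Assumption: germacrane numbering is used for locants (C1 ketone, C2=C3 of the furanone, C4=C5, C6 lactone carbinol, C7, C8 acyloxy, C9 acetoxy, C10 quaternary, C11–C13 methylene lactone), TBS = tert-butyldimethylsilyl, and commercial aqueous 2,2-dimethoxyacetaldehyde is dried before use.

Step 1
Reactants: 1 2,2-dimethoxyacetaldehyde; 2 ethyl 2-[bis(2,2,2-trifluoroethoxy)phosphoryl]propanoate
Product: 3 ethyl (2Z)-4,4-dimethoxy-2-methylbut-2-enoate
Conditions: KN(SiMe3)2, 18-crown-6, THF, −78 °C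
Reagents that add atoms: none
Why: Still–Gennari variant of the Horner–Wadsworth–Emmons olefination, in which the electron-poor phosphonate under dissociating conditions should eliminate kinetically to the Z enoate (ester cis to the acetal carbon, the later C3/C6 cis relationship).

Step 2
Reactants: 3 ethyl (2Z)-4,4-dimethoxy-2-methylbut-2-enoate
Product: 4 (2Z)-N,4,4-trimethoxy-N,2-dimethylbut-2-enamide
Conditions: MeNHOMe·HCl, i-PrMgCl, THF, −20 → 0 °C
Reagents that add atoms: N,O-dimethylhydroxylamine hydrochloride, CNOC.Cl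
Why: Weinreb amide formation by aminolysis of the ester with the chloromagnesium amide should leave the acetal and the alkene geometry untouched.

Step 3
Reactants: 4 (2Z)-N,4,4-trimethoxy-N,2-dimethylbut-2-enamide
Product: 5 (3Z)-5,5-dimethoxy-3-methylpent-3-en-2-one
Conditions: MeMgBr, THF, −78 → 0 °C
Reagents that add atoms: methylmagnesium bromide, C[Mg]Br
Why: Weinreb ketone synthesis, where the stable magnesium chelate prevents over-addition so that exactly one methyl group (C2) is delivered.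

Step 4
Reactants: 6 (2S)-but-3-ene-1,2-diol
Product: 7 (2S)-1,2-bis(TBSO)but-3-ene
Conditions: TBSCl, imidazole, DMF, 23 °C
Reagents that add atoms: tert-butyldimethylsilyl chloride, CC(C)(C)[Si](C)(C)Cl
Why: Exhaustive silylation of both hydroxyl groups under imidazole catalysis, with the stereocentre (later C8) not involved.

Step 5
Reactants: 7 (2S)-1,2-bis(TBSO)but-3-ene
Product: 8 (2S)-2-(TBSO)but-3-en-1-ol
Conditions: HF·pyridine, pyridine, THF, 0 °C
Reagents that add atoms: none
Why: Buffered fluoride cleaves the less hindered primary silyl ether faster than the secondary one, which frees only the carbinol that becomes C9.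

Step 6
Reactants: 8 (2S)-2-(TBSO)but-3-en-1-ol
Product: 9 (2S)-2-(TBSO)but-3-enal
Conditions: Dess–Martin periodinane, pyridine, CH2Cl2, 0 °C
Reagents that add atoms: none
Why: Dess–Martin oxidation under buffered, amine-base-free conditions should give the α-silyloxy aldehyde without epimerization or migration of the β,γ-double bond.

Step 7
Reactants: 9 (2S)-2-(TBSO)but-3-enal; 2 ethyl 2-[bis(2,2,2-trifluoroethoxy)phosphoryl]propanoate
Product: 10 ethyl (2Z,4S)-4-(TBSO)-2-methylhexa-2,5-dienoate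
Conditions: KN(SiMe3)2, 18-crown-6, THF, −78 °C
Reagents that add atoms: none
Why: Still–Gennari olefination at −78 °C should give the Z-trisubstituted enoate (C1 cis to C8) without loss of the α-stereocentre, the geometry that later becomes the cis epoxide.

Step 8
Reactants: 10 ethyl (2Z,4S)-4-(TBSO)-2-methylhexa-2,5-dienoate
Product: 11 (2Z,4S)-4-(TBSO)-2-methylhexa-2,5-dien-1-ol
Conditions: i-Bu2AlH, CH2Cl2, −78 °C
Reagents that add atoms: none
Why: 1,2-Reduction of the enoate by the aluminium hydride gives the allylic alcohol with the Z geometry retained.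

Step 9
Reactants: 11 (2Z,4S)-4-(TBSO)-2-methylhexa-2,5-dien-1-ol
Product: 12 [(2R,3S)-3-[(1S)-1-(TBSO)prop-2-en-1-yl]-2-methyloxiran-2-yl]methanol
Conditions: Ti(Oi-Pr)4, D-(−)-diisopropyl tartrate, t-BuOOH, 4 Å molecular sieves, CH2Cl2, −20 °C
Reagents that add atoms: tert-butyl hydroperoxide, CC(C)(C)OO
Why: Sharpless asymmetric epoxidation, in which the D-(−)-tartrate complex should deliver oxygen to the face that gives the (9S,10R) epoxide, syn addition keeps C1 and C8 cis, and the vinyl group without an allylic hydroxyl is not touched.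

Step 10
Reactants: 12 [(2R,3S)-3-[(1S)-1-(TBSO)prop-2-en-1-yl]-2-methyloxiran-2-yl]methanol
Product: 13 (2S,3S)-3-[(1S)-1-(TBSO)prop-2-en-1-yl]-2-methyloxirane-2-carboxylic acid
Conditions: TEMPO (cat.), PhI(OAc)2, MeCN/H2O, 23 °C
Reagents that add atoms: water, O
Why: Oxoammonium oxidation of the primary alcohol through the aldehyde hydrate should give the glycidic acid without touching the epoxide, the alkene or the silyl ether.

Step 11
Reactants: 13 (2S,3S)-3-[(1S)-1-(TBSO)prop-2-en-1-yl]-2-methyloxirane-2-carboxylic acid; 5 (3Z)-5,5-dimethoxy-3-methylpent-3-en-2-one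
Product: 16 (2R)-2-[(1S,2S)-2-(TBSO)-1-hydroxybut-3-en-1-yl]-5-[(1Z)-3,3-dimethoxy-1-methylprop-1-en-1-yl]-2-methylfuran-3(2H)-one, via acyl imidazole 14 (not isolated), via epoxy diketone 15 (not isolated)
Conditions: 13, CDI, THF, 23 °C; then added to 5 and LiN(SiMe3)2 (2.2 equiv each) in THF at −78 °C, warm to 0 °C; then DMPU, 40 °C
Reagents that add atoms: none
Why: Proposed new method: the kinetic lithium enolate of 5 (deprotonation of the C2 methyl group) is C-acylated by acyl imidazole 14 in a crossed Claisen condensation (C2–C1 bond), and the lithium diketonate of 15, once DMPU has loosened its chelate, attacks the α-keto epoxide carbon C10 with its C3 enolate oxygen (O–C10 bond); the closest known reactions are the acylation of ketone enolates by acyl imidazoles and the base-induced O-alkylative closure of 4-bromo-1,3-diketones to 3(2H)-furanones. The furanone ring closes in the 5-exo-tet mode with the enolate oxygen as nucleophile, an in-plane O-alkylation that Baldwin's rules for enolates allow. C10 is set by stereospecific SN2 inversion of the (10S) epoxide carbon fixed in step 9, and C9 keeps its configuration as the liberated alkoxide. The step needs C- over O-acylation (lithium counter-ion, THF, −78 °C), enolization at C2 and not at the γ position of the enone (kinetic amide base), and 5-exo opening at the tertiary C10 in preference to 6-endo opening at C9, which the collinear exo trajectory, the SN2-activating α-carbonyl group and the branched, oxygenated C8 next to C9 should secure. C-Alkylation cannot compete because it would form a three- or four-membered ring.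

Step 12
Reactants: 16 (2R)-2-[(1S,2S)-2-(TBSO)-1-hydroxybut-3-en-1-yl]-5-[(1Z)-3,3-dimethoxy-1-methylprop-1-en-1-yl]-2-methylfuran-3(2H)-one
Product: 17 (1S,2S)-2-(TBSO)-1-[(2R)-5-[(1Z)-3,3-dimethoxy-1-methylprop-1-en-1-yl]-2-methyl-3-oxo-2,3-dihydrofuran-2-yl]but-3-en-1-yl acetate
Conditions: Ac2O, DMAP, pyridine, CH2Cl2, 23 °C
Reagents that add atoms: acetic anhydride, CC(=O)OC(C)=O
Why: Nucleophilic-catalysed acetylation of the only free hydroxyl installs the C9 acetate of the target.

Step 13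
Reactants: 17 (1S,2S)-2-(TBSO)-1-[(2R)-5-[(1Z)-3,3-dimethoxy-1-methylprop-1-en-1-yl]-2-methyl-3-oxo-2,3-dihydrofuran-2-yl]but-3-en-1-yl acetate
Product: 19 (1S,2R)-2-(TBSO)-1-[(2R)-5-[(1Z)-3,3-dimethoxy-1-methylprop-1-en-1-yl]-2-methyl-3-oxo-2,3-dihydrofuran-2-yl]-3-oxopropyl acetate, via vicinal diol 18 (not isolated)
Conditions: OsO4 (cat.), NMO, acetone/H2O, 0 °C; then NaIO4
Reagents that add atoms: N-methylmorpholine N-oxide, C[N+]1([O-])CCOCC1
Why: Upjohn dihydroxylation followed by periodate cleavage (Lemieux–Johnson type), in which the isolated monosubstituted alkene should react faster than the two conjugated, electron-poor alkenes of the dienone and leave the C7 aldehyde.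

Step 14
Reactants: 19 (1S,2R)-2-(TBSO)-1-[(2R)-5-[(1Z)-3,3-dimethoxy-1-methylprop-1-en-1-yl]-2-methyl-3-oxo-2,3-dihydrofuran-2-yl]-3-oxopropyl acetate; 20 methyl prop-2-ynoate
Product: 22 methyl (4S,5S)-5-acetoxy-4-(TBSO)-5-[(2R)-5-[(1Z)-3,3-dimethoxy-1-methylprop-1-en-1-yl]-2-methyl-3-oxo-2,3-dihydrofuran-2-yl]-3-hydroxy-2-methylidenepentanoate as the mixture of C3 epimers, via vinylalane 21 (not isolated)
Conditions: 20, i-Bu2AlH, NMO, THF, 0 °C; then 19, 0 → 23 °C
Reagents that add atoms: none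
Why: Vinylalumination, in which the α-aluminio acrylate from hydroalumination of the propiolate adds 1,2 to the aldehyde much faster than to the vinylogous ester carbonyl and gives the Morita–Baylis–Hillman-type adduct, whose new carbinol centre becomes sp2 in step 16.

Step 15
Reactants: 22 methyl (4S,5S)-5-acetoxy-4-(TBSO)-5-[(2R)-5-[(1Z)-3,3-dimethoxy-1-methylprop-1-en-1-yl]-2-methyl-3-oxo-2,3-dihydrofuran-2-yl]-3-hydroxy-2-methylidenepentanoate
Product: 23 methyl (4S,5S)-5-acetoxy-4-(TBSO)-3-hydroxy-2-methylidene-5-[(2R)-2-methyl-5-[(1Z)-1-methyl-3-oxoprop-1-en-1-yl]-3-oxo-2,3-dihydrofuran-2-yl]pentanoate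
Conditions: PPTS, acetone/H2O, 23 °C
Reagents that add atoms: water, O
Why: Mild acid hydrolysis of the allylic dimethyl acetal should unmask the Z-enal (C6) while the secondary silyl ether and the acetate survive.

Step 16
Reactants: 23 methyl (4S,5S)-5-acetoxy-4-(TBSO)-3-hydroxy-2-methylidene-5-[(2R)-2-methyl-5-[(1Z)-1-methyl-3-oxoprop-1-en-1-yl]-3-oxo-2,3-dihydrofuran-2-yl]pentanoate
Product: 24 methyl (2Z,4S,5S)-5-acetoxy-2-(bromomethyl)-4-(TBSO)-5-[(2R)-2-methyl-5-[(1Z)-1-methyl-3-oxoprop-1-en-1-yl]-3-oxo-2,3-dihydrofuran-2-yl]pent-2-enoate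
Conditions: NBS, Me2S, CH2Cl2, 0 → 23 °C
Reagents that add atoms: N-bromosuccinimide, O=C1CCC(=O)N1Br
Why: Corey–Kim-type activation of the allylic alcohol and SN2′ delivery of bromide should give the transposed primary bromide as the thermodynamically preferred Z isomer (C8 cis to CH2Br) from both C7 epimers.

Step 17
Reactants: 24 methyl (2Z,4S,5S)-5-acetoxy-2-(bromomethyl)-4-(TBSO)-5-[(2R)-2-methyl-5-[(1Z)-1-methyl-3-oxoprop-1-en-1-yl]-3-oxo-2,3-dihydrofuran-2-yl]pent-2-enoate
Product: 26 (6R,7S,8S,9S,10R)-9-acetoxy-8-(TBSO)-1-oxo-3,10-epoxygermacra-2,4Z,11(13)-trien-12,6-olide, via hydroxy ester 25 (not isolated)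
Conditions: CrCl2, THF, 23 °C, slow addition of 24 (high dilution)
Reagents that add atoms: none
Why: Intramolecular Nozaki–Hiyama allylation under Barbier conditions, in which the allylchromium should add through its γ-carbon C7 to the C6 aldehyde in a chair-like cyclic transition state that places the C5 and C8 chains anti (trans-lactone after lactonization of the chromium alkoxide onto the methyl ester), with the C8 silyloxy centre and the rigid Z-alkenyl furanone bridge selecting the face of C7.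

Step 18
Reactants: 26 (6R,7S,8S,9S,10R)-9-acetoxy-8-(TBSO)-1-oxo-3,10-epoxygermacra-2,4Z,11(13)-trien-12,6-olide
Product: 27 9-acetoxy-8-hydroxy-1-oxo-3,10-epoxygermacra-2,4Z,11(13)-trien-12,6-olide with the spatial arrangement of the target at C6 to C10 (formally 6R,7R,8S,9S,10R)
Conditions: HF·pyridine, THF, 0 → 23 °C
Reagents that add atoms: none
Why: Acidic fluoride removes the secondary silyl ether without base, so that the C9 acetate should not migrate and the methylene lactone is not attacked.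

Step 19
Reactants: 28 tert-butyl prop-2-enoate; 29 acetaldehyde
Product: 30 tert-butyl 3-hydroxy-2-methylidenebutanoate (racemic)
Conditions: DABCO, dioxane/H2O, 23 °C, sealed vessel
Reagents that add atoms: none
Why: Morita–Baylis–Hillman reaction of the acrylate with acetaldehyde, whose racemic carbinol centre is removed again in step 21.

Step 20
Reactants: 30 tert-butyl 3-hydroxy-2-methylidenebutanoate
Product: 31 tert-butyl 3-acetoxy-2-methylidenebutanoate (racemic)
Conditions: Ac2O, DMAP (cat.), Et3N, CH2Cl2, 0 °C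
Reagents that add atoms: acetic anhydride, CC(=O)OC(C)=O
Why: Standard acetylation of the secondary allylic alcohol.

Step 21
Reactants: 31 tert-butyl 3-acetoxy-2-methylidenebutanoate
Product: 32 tert-butyl (2E)-2-(acetoxymethyl)but-2-enoate
Conditions: DABCO (cat.), THF, 65 °C
Reagents that add atoms: none
Why: Amine-catalysed 1,3-transposition of the acetate (SN2′ addition of DABCO, then SN2′ return of acetate) should equilibrate to the more substituted alkene with the methyl group trans to the ester, the geometry of the target side chain.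

Step 22
Reactants: 32 tert-butyl (2E)-2-(acetoxymethyl)but-2-enoate
Product: 33 (2E)-2-(acetoxymethyl)but-2-enoic acid
Conditions: CF3CO2H, CH2Cl2, 0 → 23 °C
Reagents that add atoms: none
Why: Acidolysis of the tert-butyl ester through the tert-butyl cation leaves the primary acetate and the alkene geometry intact.

Step 23
Reactants: 27 9-acetoxy-8-hydroxy-1-oxo-3,10-epoxygermacra-2,4Z,11(13)-trien-12,6-olide; 33 (2E)-2-(acetoxymethyl)but-2-enoic acid
Product: 35 (6R,7S,8S,9S,10R)-9-acetoxy-8-[(2E)-2-(acetoxymethyl)but-2-enoyloxy]-1-oxo-3,10-epoxygermacra-2,4Z,11(13)-trien-12,6-olide (CNP0325609.1), via mixed anhydride 34 (not isolated)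
Conditions: 33, 2,4,6-trichlorobenzoyl chloride, Et3N, toluene, 23 °C; then 27, DMAP, 23 °C
Reagents that add atoms: none
Why: Yamaguchi esterification acylates the hindered C8 hydroxyl with retention at C8, and acylation should be faster than migration of the neighbouring acetate.

Compound list

1 | 2,2-dimethoxyacetaldehyde | COC(OC)C=O | starting material
2 | ethyl 2-[bis(2,2,2-trifluoroethoxy)phosphoryl]propanoate | CCOC(=O)C(C)P(=O)(OCC(F)(F)F)OCC(F)(F)F | starting material
3 | ethyl (2Z)-4,4-dimethoxy-2-methylbut-2-enoate | CCOC(=O)/C(C)=C\C(OC)OC | intermediate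
4 | (2Z)-N,4,4-trimethoxy-N,2-dimethylbut-2-enamide | CON(C)C(=O)/C(C)=C\C(OC)OC | intermediate
5 | (3Z)-5,5-dimethoxy-3-methylpent-3-en-2-one | CC(=O)/C(C)=C\C(OC)OC | intermediate
6 | (2S)-but-3-ene-1,2-diol | OC[C@@H](O)C=C | starting material
7 | (2S)-1,2-bis(tert-butyldimethylsilyloxy)but-3-ene | CC(C)(C)[Si](C)(C)OC[C@@H](O[Si](C)(C)C(C)(C)C)C=C | intermediate
8 | (2S)-2-(tert-butyldimethylsilyloxy)but-3-en-1-ol | OC[C@@H](O[Si](C)(C)C(C)(C)C)C=C | intermediate
9 | (2S)-2-(tert-butyldimethylsilyloxy)but-3-enal | O=C[C@@H](O[Si](C)(C)C(C)(C)C)C=C | intermediate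
10 | ethyl (2Z,4S)-4-(tert-butyldimethylsilyloxy)-2-methylhexa-2,5-dienoate | CCOC(=O)/C(C)=C\[C@@H](O[Si](C)(C)C(C)(C)C)C=C | intermediate
11 | (2Z,4S)-4-(tert-butyldimethylsilyloxy)-2-methylhexa-2,5-dien-1-ol | OC/C(C)=C\[C@@H](O[Si](C)(C)C(C)(C)C)C=C | intermediate
12 | [(2R,3S)-3-[(1S)-1-(tert-butyldimethylsilyloxy)prop-2-en-1-yl]-2-methyloxiran-2-yl]methanol | OC[C@@]1(C)O[C@H]1[C@@H](O[Si](C)(C)C(C)(C)C)C=C | intermediate
13 | (2S,3S)-3-[(1S)-1-(tert-butyldimethylsilyloxy)prop-2-en-1-yl]-2-methyloxirane-2-carboxylic acid | OC(=O)[C@@]1(C)O[C@H]1[C@@H](O[Si](C)(C)C(C)(C)C)C=C | intermediate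
14 | 1-[(2S,3S)-3-[(1S)-1-(tert-butyldimethylsilyloxy)prop-2-en-1-yl]-2-methyloxirane-2-carbonyl]imidazole | O=C(n1ccnc1)[C@@]2(C)O[C@H]2[C@@H](O[Si](C)(C)C(C)(C)C)C=C | intermediate (not isolated)
15 | (4Z)-1-[(2S,3S)-3-[(1S)-1-(tert-butyldimethylsilyloxy)prop-2-en-1-yl]-2-methyloxiran-2-yl]-6,6-dimethoxy-4-methylhex-4-ene-1,3-dione | COC(OC)/C=C(/C)C(=O)CC(=O)[C@@]1(C)O[C@H]1[C@@H](O[Si](C)(C)C(C)(C)C)C=C | intermediate (not isolated)
16 | (2R)-2-[(1S,2S)-2-(tert-butyldimethylsilyloxy)-1-hydroxybut-3-en-1-yl]-5-[(1Z)-3,3-dimethoxy-1-methylprop-1-en-1-yl]-2-methylfuran-3(2H)-one | COC(OC)/C=C(/C)C1=CC(=O)[C@](C)(O1)[C@@H](O)[C@@H](O[Si](C)(C)C(C)(C)C)C=C | intermediate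
17 | (1S,2S)-2-(tert-butyldimethylsilyloxy)-1-[(2R)-5-[(1Z)-3,3-dimethoxy-1-methylprop-1-en-1-yl]-2-methyl-3-oxo-2,3-dihydrofuran-2-yl]but-3-en-1-yl acetate | COC(OC)/C=C(/C)C1=CC(=O)[C@](C)(O1)[C@@H](OC(C)=O)[C@@H](O[Si](C)(C)C(C)(C)C)C=C | intermediate
18 | 3,4-dihydroxybutyl analogue of 17 (vicinal diol from the vinyl group, C7 epimers) | COC(OC)/C=C(/C)C1=CC(=O)[C@](C)(O1)[C@@H](OC(C)=O)[C@@H](O[Si](C)(C)C(C)(C)C)C(O)CO | intermediate (not isolated)
19 | (1S,2R)-2-(tert-butyldimethylsilyloxy)-1-[(2R)-5-[(1Z)-3,3-dimethoxy-1-methylprop-1-en-1-yl]-2-methyl-3-oxo-2,3-dihydrofuran-2-yl]-3-oxopropyl acetate | COC(OC)/C=C(/C)C1=CC(=O)[C@](C)(O1)[C@@H](OC(C)=O)[C@@H](O[Si](C)(C)C(C)(C)C)C=O | intermediate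
20 | methyl prop-2-ynoate | C#CC(=O)OC | starting material
21 | methyl 2-(diisobutylalumanyl)prop-2-enoate | C=C(C(=O)OC)[Al](CC(C)C)CC(C)C | intermediate (not isolated)
22 | methyl (4S,5S)-5-acetoxy-4-(tert-butyldimethylsilyloxy)-5-[(2R)-5-[(1Z)-3,3-dimethoxy-1-methylprop-1-en-1-yl]-2-methyl-3-oxo-2,3-dihydrofuran-2-yl]-3-hydroxy-2-methylidenepentanoate (C3 epimers) | COC(OC)/C=C(/C)C1=CC(=O)[C@](C)(O1)[C@@H](OC(C)=O)[C@@H](O[Si](C)(C)C(C)(C)C)C(O)C(=C)C(=O)OC | intermediate
23 | methyl (4S,5S)-5-acetoxy-4-(tert-butyldimethylsilyloxy)-3-hydroxy-2-methylidene-5-[(2R)-2-methyl-5-[(1Z)-1-methyl-3-oxoprop-1-en-1-yl]-3-oxo-2,3-dihydrofuran-2-yl]pentanoate (C3 epimers) | O=C/C=C(/C)C1=CC(=O)[C@](C)(O1)[C@@H](OC(C)=O)[C@@H](O[Si](C)(C)C(C)(C)C)C(O)C(=C)C(=O)OC | intermediate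
24 | methyl (2Z,4S,5S)-5-acetoxy-2-(bromomethyl)-4-(tert-butyldimethylsilyloxy)-5-[(2R)-2-methyl-5-[(1Z)-1-methyl-3-oxoprop-1-en-1-yl]-3-oxo-2,3-dihydrofuran-2-yl]pent-2-enoate | O=C/C=C(/C)C1=CC(=O)[C@](C)(O1)[C@@H](OC(C)=O)[C@@H](O[Si](C)(C)C(C)(C)C)/C=C(\CBr)C(=O)OC | intermediate
25 | methyl 2-[(6R,7S,8S,9S,10R)-9-acetoxy-8-(tert-butyldimethylsilyloxy)-6-hydroxy-1-oxo-3,10-epoxygermacra-2,4Z-dien-7-yl]prop-2-enoate | O[C@@H]1/C=C(/C)C2=CC(=O)[C@](C)(O2)[C@@H](OC(C)=O)[C@@H](O[Si](C)(C)C(C)(C)C)[C@H]1C(=C)C(=O)OC | intermediate (not isolated)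
26 | (6R,7S,8S,9S,10R)-9-acetoxy-8-(tert-butyldimethylsilyloxy)-1-oxo-3,10-epoxygermacra-2,4Z,11(13)-trien-12,6-olide | C=C1C(=O)O[C@@H]2/C=C(/C)C3=CC(=O)[C@](C)(O3)[C@@H](OC(C)=O)[C@@H](O[Si](C)(C)C(C)(C)C)[C@@H]12 | intermediate
27 | 9-acetoxy-8-hydroxy-1-oxo-3,10-epoxygermacra-2,4Z,11(13)-trien-12,6-olide, configured as the target (formally 6R,7R,8S,9S,10R) | C=C1C(=O)O[C@@H]2/C=C(/C)C3=CC(=O)[C@](C)(O3)[C@@H](OC(C)=O)[C@@H](O)[C@@H]12 | intermediate
28 | tert-butyl prop-2-enoate | C=CC(=O)OC(C)(C)C | starting material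
29 | acetaldehyde | CC=O | starting material
30 | tert-butyl 3-hydroxy-2-methylidenebutanoate (racemic) | CC(O)C(=C)C(=O)OC(C)(C)C | intermediate
31 | tert-butyl 3-acetoxy-2-methylidenebutanoate (racemic) | CC(OC(C)=O)C(=C)C(=O)OC(C)(C)C | intermediate
32 | tert-butyl (2E)-2-(acetoxymethyl)but-2-enoate | CC(C)(C)OC(=O)/C(=C/C)COC(C)=O | intermediate
33 | (2E)-2-(acetoxymethyl)but-2-enoic acid | OC(=O)/C(=C/C)COC(C)=O | intermediate
34 | (2E)-2-(acetoxymethyl)but-2-enoic 2,4,6-trichlorobenzoic anhydride | O=C(OC(=O)/C(=C/C)COC(C)=O)c1c(Cl)cc(Cl)cc1Cl | intermediate (not isolated)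
35 | (6R,7S,8S,9S,10R)-9-acetoxy-8-[(2E)-2-(acetoxymethyl)but-2-enoyloxy]-1-oxo-3,10-epoxygermacra-2,4Z,11(13)-trien-12,6-olide | C=C1C(=O)O[C@@H]2/C=C(/C)C3=CC(=O)[C@](C)(O3)[C@@H](OC(C)=O)[C@@H](OC(=O)/C(=C/C)COC(C)=O)[C@@H]12 | target

Total step count: 23. Longest linear sequence: 16 steps (steps 4–18, then step 23).

Steps most likely to fail

Step 11 (Proposed new method). The hindered acyl imidazole may be acylated slowly, the lithium diketonate may stay chelated and not open the epoxide, or the epoxide may open 6-endo at C9. The fallback uses known chemistry only: a neighbouring group opens the epoxide at C10, and the furanone is closed at O–C3 by cyclodehydration of an α′-hydroxy 1,3-diketone. It sets out from 12 and comes back at 16.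
- Phenyl isocyanate converts 12 to the phenylcarbamate of 12, F1.
- BF3·OEt2 followed by dilute acid lets the carbamate oxygen attack C10 with inversion and gives (4S)-4-[(1S,2S)-2-(TBSO)-1-hydroxybut-3-en-1-yl]-4-methyl-1,3-dioxolan-2-one, F2.
- K2CO3 in methanol gives (2S,3S,4S)-4-(TBSO)-2-methylhex-5-ene-1,2,3-triol, F3.
- TEMPO and PhI(OAc)2 oxidise only the primary alcohol to (2R,3S,4S)-4-(TBSO)-2,3-dihydroxy-2-methylhex-5-enal, F4.
- TMSCl and imidazole give its 2,3-bis(trimethylsilyl) ether, F5.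
- The lithium enolate of 5 adds to F5 to give the aldol adduct, F6.
- Dess–Martin periodinane gives the 1,3-diketone, F7.
- PPTS in methanol removes both trimethylsilyl groups, and the tertiary C10 hydroxyl adds to the C3 carbonyl with loss of water to give 16.

C10 is inverted once relative to the epoxide in this sequence as in the main route, so the same configuration should result.

Step 17. The ten-membered ring closure may give way to oligomerization, to transannular attack of the allylchromium on the C1 carbonyl (a five-membered ring), or to the wrong face at C6 and C7. The fallback changes the allyl donor and the way the allylmetal is generated. It sets out from 23 and comes back at 26. Acetylation of 23 gives the allylic acetate of 23, F8. Pd(PPh3)4 (zerovalent palladium) with InI in THF then ionizes the acetate to a π-allylpalladium complex that is transmetalated to an allylindium species at low stationary concentration; this adds to the C6 aldehyde through 25 and lactonizes to 26.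

Step 9. The titanium tartrate epoxidation is slow and poorly selective for Z-allylic alcohols with a branched cis substituent, and the reagent may work against the bias of the C8 centre. The fallback replaces reagent control by ring control. It sets out from 10 and comes back at 16, bypassing steps 8 to 10.
- Aqueous HF in MeCN removes the silyl group and the Z-hydroxy ester lactonizes to (5S)-5-ethenyl-3-methylfuran-2(5H)-one, F9.
- NaOCl in pyridine epoxidizes the butenolide anti to the vinyl group to give (3S,4S,5S)-5-ethenyl-3,4-epoxy-3-methyloxolan-2-one, F10, which has the (9S,10S) epoxide needed.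
- MeNHOMe·HCl and i-PrMgCl open the lactone to (2S,3S)-3-[(1S)-1-hydroxyprop-2-en-1-yl]-N-methoxy-N,2-dimethyloxirane-2-carboxamide, F11.
- TBSOTf and 2,6-lutidine give its TBS ether, F12.
- F12 replaces 14 in step 11 and acylates the enolate of 5 to 15 and on to 16.

Further compounds
F1 | step 11 | [(2R,3S)-3-[(1S)-1-(tert-butyldimethylsilyloxy)prop-2-en-1-yl]-2-methyloxiran-2-yl]methyl N-phenylcarbamate | O=C(Nc1ccccc1)OC[C@@]2(C)O[C@H]2[C@@H](O[Si](C)(C)C(C)(C)C)C=C
F2 | step 11 | (4S)-4-[(1S,2S)-2-(tert-butyldimethylsilyloxy)-1-hydroxybut-3-en-1-yl]-4-methyl-1,3-dioxolan-2-one | O=C1OC[C@](C)(O1)[C@@H](O)[C@@H](O[Si](C)(C)C(C)(C)C)C=C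
F3 | step 11 | (2S,3S,4S)-4-(tert-butyldimethylsilyloxy)-2-methylhex-5-ene-1,2,3-triol | OC[C@](C)(O)[C@@H](O)[C@@H](O[Si](C)(C)C(C)(C)C)C=C
F4 | step 11 | (2R,3S,4S)-4-(tert-butyldimethylsilyloxy)-2,3-dihydroxy-2-methylhex-5-enal | O=C[C@](C)(O)[C@@H](O)[C@@H](O[Si](C)(C)C(C)(C)C)C=C
F5 | step 11 | (2R,3S,4S)-4-(tert-butyldimethylsilyloxy)-2-methyl-2,3-bis(trimethylsilyloxy)hex-5-enal | O=C[C@](C)(O[Si](C)(C)C)[C@@H](O[Si](C)(C)C)[C@@H](O[Si](C)(C)C(C)(C)C)C=C
F6 | step 11 | aldol adduct of F5 and 5 (C1 carbinol epimers) | COC(OC)/C=C(/C)C(=O)CC(O)[C@](C)(O[Si](C)(C)C)[C@@H](O[Si](C)(C)C)[C@@H](O[Si](C)(C)C(C)(C)C)C=C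
F7 | step 11 | 1,3-diketone from oxidation of F6 | COC(OC)/C=C(/C)C(=O)CC(=O)[C@](C)(O[Si](C)(C)C)[C@@H](O[Si](C)(C)C)[C@@H](O[Si](C)(C)C(C)(C)C)C=C
F8 | step 17 | 3-O-acetate of 23 (allylic acetate, C3 epimers) | O=C/C=C(/C)C1=CC(=O)[C@](C)(O1)[C@@H](OC(C)=O)[C@@H](O[Si](C)(C)C(C)(C)C)C(OC(C)=O)C(=C)C(=O)OC
F9 | step 9 | (5S)-5-ethenyl-3-methylfuran-2(5H)-one | O=C1O[C@@H](C=C)C=C1C
F10 | step 9 | (3S,4S,5S)-5-ethenyl-3,4-epoxy-3-methyloxolan-2-one | O=C1O[C@@H](C=C)[C@@H]2O[C@]12C
F11 | step 9 | (2S,3S)-3-[(1S)-1-hydroxyprop-2-en-1-yl]-N-methoxy-N,2-dimethyloxirane-2-carboxamide | CON(C)C(=O)[C@@]1(C)O[C@H]1[C@@H](O)C=C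
F12 | step 9 | (2S,3S)-3-[(1S)-1-(tert-butyldimethylsilyloxy)prop-2-en-1-yl]-N-methoxy-N,2-dimethyloxirane-2-carboxamide | CON(C)C(=O)[C@@]1(C)O[C@H]1[C@@H](O[Si](C)(C)C(C)(C)C)C=C
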